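## Retrosynthetic overview

1. The target ⇐ its 7-O-TIPS ether; the only operation after the stereocentre is set is a buffered desilylation.
2. The C2–C1' bond and the C2 stereocentre are made together by a proposed catalytic asymmetric ortho-Friedel–Crafts hydroarylation of a 5-hydroxy-6-prenylchromone with 2,2-dimethyl-2H-chromen-7-ol.
3. The chromone ⇐ 5,7-dihydroxychromone by 7-O-silylation, 5-O-allylation, Claisen rearrangement to C6 and cross-metathesis; this fixes the 6-prenyl regiochemistry.
4. The chromenol ⇐ resorcinol + 3-methylbut-2-enoic acid (chromanone, then reduction and dehydration).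
5. Ring order: the A/C pyranone is bought preformed, the B-ring pyran is built on its own fragment, and no ring is formed after the union.

Assumption: 5,7-dihydroxychromone is taken as a purchasable starting material.
Assumption: the ligand enantiomer that delivers (2S)-13 is used in step 8; the facial sense of a new reaction cannot be known in advance, so it is checked by chiral HPLC/CD.

## Route

**Step 1**
Reactants: 1, 5,7-dihydroxy-4H-chromen-4-one
Product: 2, 5-hydroxy-7-[(triisopropylsilyl)oxy]-4H-chromen-4-one
Conditions: TIPSCl (1.1 equiv), imidazole, DMF, 0 °C → rt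
Reagents that add atoms: TIPSCl, CC(C)[Si](Cl)(C(C)C)C(C)C
Why: Chemoselective O-silylation; the 5-OH is hydrogen-bonded to the C4 carbonyl and hindered, so the bulky silyl chloride reacts only at the free, more acidic 7-OH.

**Step 2**
Reactants: 2; 3, allyl alcohol (prop-2-en-1-ol)
Product: 4, 5-(allyloxy)-7-[(triisopropylsilyl)oxy]-4H-chromen-4-one
Conditions: PPh3, DIAD, THF, 0 °C → rt
Reagents that add atoms: allyl alcohol (reactant 3), C=CCO
Why: Mitsunobu etherification alkylates the chelated 5-OH under neutral conditions that leave the aryl silyl ether and the chromone intact.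

**Step 3**
Reactants: 4
Product: 5, 6-allyl-5-hydroxy-7-[(triisopropylsilyl)oxy]-4H-chromen-4-one
Conditions: PhNEt2, 200 °C, sealed tube, degassed
Reagents that add atoms: none
Why: Aromatic Claisen rearrangement; C6 is the only unsubstituted ortho position of the O5 allyl ether (C4a is quaternary), so the allyl group goes to C6 and the regenerated 5-OH re-chelates the carbonyl.

**Step 4**
Reactants: 5; 6, 2-methylbut-2-ene
Product: 7, 5-hydroxy-6-(3-methylbut-2-en-1-yl)-7-[(triisopropylsilyl)oxy]-4H-chromen-4-one
Conditions: Grubbs II (5 mol%), 2-methylbut-2-ene/CH2Cl2, 40 °C, sealed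
Reagents that add atoms: 2-methylbut-2-ene (reactant 6), CC=C(C)C
Why: Olefin cross-metathesis converts the terminal allyl into prenyl, while the electron-poor, oxygen-substituted chromone C2=C3 does not react.

**Step 5**
Reactants: 8, resorcinol; 9, 3-methylbut-2-enoic acid
Product: 10, 7-hydroxy-2,2-dimethylchroman-4-one
Conditions: P2O5/MeSO3H (Eaton's reagent), 70 °C
Reagents that add atoms: none (both partners are numbered reactants; water is lost)
Why: Friedel–Crafts acylation at C4 of resorcinol followed by intramolecular oxa-Michael addition of the ortho-OH gives the 7-hydroxychromanone regioselectively.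

**Step 6**
Reactants: 10
Product: 11, 2,2-dimethylchromane-4,7-diol (racemic at C4)
Conditions: NaBH4 (3 equiv), THF/MeOH, 0 °C → rt
Reagents that add atoms: none
Why: Borohydride reduction of the aryl ketone; the C4 stereocentre is irrelevant because it is destroyed in step 7.

**Step 7**
Reactants: 11
Product: 12, 2,2-dimethyl-2H-chromen-7-ol
Conditions: p-TsOH·H2O (5 mol%), toluene, 70 °C, 30 min; NaHCO3 quench
Reagents that add atoms: none
Why: Acid-catalysed E1 dehydration of the benzylic alcohol (cation stabilised by the para-OH) gives the conjugated 2H-chromene.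

**Step 8 (key step)**
Reactants: 7; 12 (1.5 equiv)
Product: 13, (2S)-5-hydroxy-2-(7-hydroxy-2,2-dimethyl-2H-chromen-6-yl)-6-(3-methylbut-2-en-1-yl)-7-[(triisopropylsilyl)oxy]chroman-4-one
Conditions: B(OPh)3 (20 mol%), 3,3'-bis[3,5-bis(trifluoromethyl)phenyl]-BINOL (20 mol%, antipode that gives the (2S) product), 4 Å MS, PhCF3, 0 °C → rt; aqueous NaHCO3 work-up
Reagents that add atoms: none (7 and 12 combine with no atoms added or lost)
Why: Proposed new method: chiral spiroborate-catalysed asymmetric ortho-C–H Friedel–Crafts hydroarylation of a 5-hydroxychromone — B(OPh)3 and the BINOL condense with the 5-OH/4-C=O chelating unit of 7 to a tetracoordinate spiroborate that gives the pyranone 4-boryloxybenzopyrylium character (C2 electrophilic); phenol 12, hydrogen-bonded through its OH to a borate oxygen acting as general base, attacks C2 through its C6 (ortho to OH and para to the ring oxygen, whereas C8 is flanked by two oxygens) on the C2 Re face left open by one 3-aryl wing, which sets (2S); rearomatisation, C3 protonation of the boron enolate and chelate exchange with fresh 7 turn the catalyst over; the closest known reaction types are chiral BINOL-borate-catalysed Diels–Alder reactions of chelating 2'-hydroxychalcones and asymmetric ortho-Friedel–Crafts additions of phenols to enones and benzopyrylium ions.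

**Step 9**
Reactants: 13
Product: 14, (2S)-5,7-dihydroxy-2-(7-hydroxy-2,2-dimethyl-2H-chromen-6-yl)-6-(3-methylbut-2-en-1-yl)chroman-4-one
Conditions: HF·pyridine, pyridine/THF, 0 °C
Reagents that add atoms: none
Why: Fluoride cleavage of the aryl silyl ether under buffered, non-basic conditions avoids the base-induced retro-oxa-Michael (chalcone) pathway that would racemise C2, and leaves the prenyl and chromene alkenes untouched.

## Compound list

1 | 5,7-dihydroxy-4H-chromen-4-one | O=c1ccoc2cc(O)cc(O)c12 | starting material
2 | 5-hydroxy-7-(triisopropylsilyloxy)-4H-chromen-4-one | O=c1ccoc2cc(O[Si](C(C)C)(C(C)C)C(C)C)cc(O)c12 | intermediate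
3 | allyl alcohol | C=CCO | starting material
4 | 5-(allyloxy)-7-(triisopropylsilyloxy)-4H-chromen-4-one | C=CCOc1cc(O[Si](C(C)C)(C(C)C)C(C)C)cc2occc(=O)c12 | intermediate
5 | 6-allyl-5-hydroxy-7-(triisopropylsilyloxy)-4H-chromen-4-one | C=CCc1c(O[Si](C(C)C)(C(C)C)C(C)C)cc2occc(=O)c2c1O | intermediate
6 | 2-methylbut-2-ene | CC=C(C)C | starting material
7 | 5-hydroxy-6-prenyl-7-(triisopropylsilyloxy)-4H-chromen-4-one | CC(C)=CCc1c(O[Si](C(C)C)(C(C)C)C(C)C)cc2occc(=O)c2c1O | intermediate
8 | resorcinol | Oc1cccc(O)c1 | starting material
9 | 3-methylbut-2-enoic acid | CC(C)=CC(=O)O | starting material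
10 | 7-hydroxy-2,2-dimethylchroman-4-one | CC1(C)CC(=O)c2ccc(O)cc2O1 | intermediate
11 | 2,2-dimethylchromane-4,7-diol (racemic) | CC1(C)CC(O)c2ccc(O)cc2O1 | intermediate
12 | 2,2-dimethyl-2H-chromen-7-ol | CC1(C)C=Cc2ccc(O)cc2O1 | intermediate
13 | (2S)-7-O-TIPS derivative of the target | CC(C)=CCc1c(O[Si](C(C)C)(C(C)C)C(C)C)cc2c(c1O)C(=O)C[C@@H](c1cc3c(cc1O)OC(C)(C)C=C3)O2 | intermediate
14 | (2S)-5,7-dihydroxy-2-(7-hydroxy-2,2-dimethyl-2H-chromen-6-yl)-6-(3-methylbut-2-en-1-yl)chroman-4-one | CC(C)=CCc1c(O)cc2c(c1O)C(=O)C[C@@H](c1cc3c(cc1O)OC(C)(C)C=C3)O2 | target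

## Step count and risks

Total steps: 9 (four to chromone 7, three to chromenol 12, coupling, deprotection).
Longest linear sequence: 6 steps (1 → 2 → 4 → 5 → 7 → 13 → 14).

Three steps most likely to fail:

1. **Step 8 (proposed new method).** Risks: the chelated chromone may not be electrophilic enough; reversible O-attack, or C-attack through C8 or the chromene C3, may compete; ee may erode by Lewis-acid ionisation of the C2–O1 bond, which the 2'-OH assists. Fallback (known chemistry): Rh(I)/chiral bisphosphine-catalysed asymmetric 1,4-addition of an arylboronic acid to the chromone (Hayashi–Miyaura type). The partner is [7-(TBSO)-2,2-dimethyl-2H-chromen-6-yl]boronic acid, made from 4-bromoresorcinol by the same chromanone → chromene sequence, then O-silylation and Br/Li/B exchange. It is added to 7 (5-OH free or as its acetate), followed by global desilylation.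

2. **Step 3 (Claisen rearrangement).** Risks: Claisen–Cope migration on to C8, or silyl loss at 200 °C next to the bulky 7-OTIPS group. Fallback: drop the sigmatropic route; iodinate 2 at C6 under 5-OH direction (BnMe3N+ ICl2−, CaCO3) and install the prenyl group by Stille coupling with tributyl(3-methylbut-2-enyl)stannane. This gives 7 directly and replaces steps 2–4.

3. **Step 9 (final desilylation).** Risks: 2'-hydroxyflavanones racemise or open to chalcones easily, and the chromene and ortho-prenylphenol are acid-sensitive. Fallback: change the protecting-group strategy at the achiral chromone stage: desilylate 7 (TBAF) and re-protect O7 as the allyl carbonate (AllocCl). The last step then becomes a neutral Pd(PPh3)4/dimedone deallylation instead of a fluoride cleavage.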